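**Plan**

- Retrosynthesis: remove the phenol silyl helper, then cut the exocyclic C3=CH(aryl) bond (aldol condensation retron) to a 4-benzyl γ-butyrolactone and silyl-protected syringaldehyde. Next cut the lactone O1–C5 bond (Baeyer–Villiger retron) to a 3-benzylcyclobutanone, and last the two ring bonds made by a ketene–alkene [2+2] cycloaddition, back to the allylarene elemicin.
- Enabling feature: without the arylidene, lactone C4 carries H, the trimethoxybenzyl group and two ring methylenes (C3 and C5) that differ only because O1 lies between C5 and C2. Deleting O1 and joining C5 to C2 gives a strained 3-substituted cyclobutanone with a mirror plane through C1 and C3.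
- Forward order: the four-membered ring is built first as a temporary ring and is expanded into the five-membered lactone. The arylidene is then attached at C3 and the silyl group is removed last.
- Stereochemistry: the only stereocenter (C4, R) arises in the ring expansion by catalyst-controlled choice between the two enantiotopic methylenes. The E alkene comes from base-mediated elimination toward the more stable isomer.

Key step: step 3

Assumption: the antipode of the phosphoric acid that delivers the R lactone is taken; the assignment rests on analogy with 3-arylcyclobutanones and is to be checked by the sign of rotation of 8 against the known (R)-4-benzyl lactone series before material is carried on.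

**Route**

Step 1
Reactants: 1 elemicin (5-allyl-1,2,3-trimethoxybenzene); 2 trichloroacetyl chloride
Product: 4 2,2-dichloro-3-(3,4,5-trimethoxybenzyl)cyclobutan-1-one (racemic), via dichloroketene 3 (not isolated)
Conditions: Zn dust (activated), POCl3, Et2O, reflux, slow addition of 2
Reagents that add atoms: none
Why: Zinc dehalogenates 2 to dichloroketene, which should add to the terminal alkene of 1 in a thermal ketene–alkene [2+2] cycloaddition with the carbonyl carbon bonding to the terminal CH2, so that the benzyl group sits at C3; POCl3 ties up ZnCl2, and the new stereocenter forms as a racemate that loses its chirality in step 2.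

Step 2
Reactants: 4 2,2-dichloro-3-(3,4,5-trimethoxybenzyl)cyclobutan-1-one
Product: 6 3-(3,4,5-trimethoxybenzyl)cyclobutan-1-one, via monochloro ketone 5 (not isolated)
Conditions: Zn dust, AcOH, 60 °C
Reagents that add atoms: none
Why: Reductive removal of both α-chlorines of an α,α-dichloroketone by zinc in acetic acid (zinc enolate formation and protonation, twice) is the standard follow-up to a dichloroketene cycloaddition and should leave the ketone and aryl ethers untouched; the product has a mirror plane and no stereocenter.

Step 3
Reactants: 6 3-(3,4,5-trimethoxybenzyl)cyclobutan-1-one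
Product: 8 (R)-4-(3,4,5-trimethoxybenzyl)dihydrofuran-2(3H)-one, via Criegee adduct 7 (not isolated)
Conditions: 3,3'-di(pyren-1-yl)-5,5',6,6',7,7',8,8'-octahydro-1,1'-binaphthalene-2,2'-diyl hydrogen phosphate (single antipode, 10 mol%), 30% aq H2O2 (1.5 equiv), CHCl3, −40 °C
Reagents that add atoms: hydrogen peroxide, OO
Why: The phosphoric acid binds ketone and H2O2 together through its P–OH and P=O groups, H2O2 adds to the strained carbonyl to give Criegee adduct 7, and the ring CH2 that lies antiperiplanar to the O–O bond then shifts from carbon to oxygen with loss of water, forming the O1–C5 bond of the lactone. The closest known reaction type is the chiral-Brønsted-acid-catalysed Baeyer–Villiger desymmetrisation of 3-substituted cyclobutanones with aqueous H2O2. The five-membered lactone ring is closed by ring expansion, a concerted 1,2-shift of a ring carbon onto oxygen (four-membered to five-membered) and not an exo or endo cyclisation, and release of the cyclobutanone strain should drive it without a peracid. The only stereocenter, C4 of the lactone (C3 of the ketone), is not itself touched; its R configuration is fixed by the chiral phosphate pocket, which decides which of the two enantiotopic CH2 groups migrates. The selectivity needed is enantiotopic-group selectivity alone: because 6 has a mirror plane through C1 and C3, both migrations give the same constitution, so no regiochemical issue arises, and the electron-rich arene should not be oxidised by H2O2 at −40 °C.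

Step 4
Reactants: 9 syringaldehyde (4-hydroxy-3,5-dimethoxybenzaldehyde)
Product: 10 4-[(tert-butyldimethylsilyl)oxy]-3,5-dimethoxybenzaldehyde
Conditions: TBSCl, imidazole, DMF, rt
Reagents that add atoms: tert-butyldimethylsilyl chloride (TBSCl), CC(C)(C)[Si](C)(C)Cl
Why: Standard silylation of a phenol masks the acidic OH that would quench the enolate in step 5, and the silyl ether can later be removed with fluoride without touching the arylidene, which hydrogenolysis of a benzyl ether would saturate.

Step 5
Reactants: 8 (R)-4-(3,4,5-trimethoxybenzyl)dihydrofuran-2(3H)-one; 10 4-[(tert-butyldimethylsilyl)oxy]-3,5-dimethoxybenzaldehyde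
Product: 12 (3S,4R)-3-{[4-(tert-butyldimethylsilyloxy)-3,5-dimethoxyphenyl](hydroxy)methyl}-4-(3,4,5-trimethoxybenzyl)dihydrofuran-2(3H)-one (both carbinol epimers), via lithium enolate 11 (not isolated)
Conditions: LiN(SiMe3)2 (1.1 equiv), THF, −78 °C; then 10, −78 °C; AcOH quench at −78 °C
Reagents that add atoms: none
Why: Aldol addition of a lactone lithium enolate to an aromatic aldehyde should take place on the enolate face opposite the C4 benzyl group to give the 3,4-trans lactone, while the carbinol configuration is left uncontrolled because C3 and the carbinol carbon both become sp2 in step 6 and the non-acidic C4 centre is not disturbed.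

Step 6
Reactants: 12 aldol adduct (both carbinol epimers)
Product: 14 (R,E)-3-{4-[(tert-butyldimethylsilyl)oxy]-3,5-dimethoxybenzylidene}-4-(3,4,5-trimethoxybenzyl)dihydrofuran-2(3H)-one, via mesylate 13 (not isolated)
Conditions: MsCl, Et3N, CH2Cl2, 0 °C; then DBU, 0 °C to rt, short reaction time
Reagents that add atoms: none
Why: Mesylation followed by E1cB elimination through the lactone enolate should give the conjugated arylidene lactone from either carbinol epimer, with the E isomer (aryl anti to the lactone carbonyl) expected as the more stable and predominant one, and short exposure to DBU should keep C4 intact.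

Step 7
Reactants: 14 silyl-protected arylidene lactone
Product: 15 (R,E)-3-(4-hydroxy-3,5-dimethoxybenzylidene)-4-(3,4,5-trimethoxybenzyl)dihydrofuran-2(3H)-one (target)
Conditions: Bu4NF, AcOH, THF, 0 °C
Reagents that add atoms: none
Why: Fluoride-mediated cleavage of an aryl silyl ether, buffered with acetic acid so that the phenoxide is protonated at once, should free the phenol without isomerising the alkene, opening the lactone or deprotonating C4.

**Compound list**

1 | elemicin (5-allyl-1,2,3-trimethoxybenzene) | C=CCc1cc(OC)c(OC)c(OC)c1 | starting material
2 | trichloroacetyl chloride | ClC(Cl)(Cl)C(=O)Cl | starting material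
3 | dichloroketene | ClC(Cl)=C=O | intermediate
4 | 2,2-dichloro-3-(3,4,5-trimethoxybenzyl)cyclobutan-1-one (racemic) | O=C1CC(Cc2cc(OC)c(OC)c(OC)c2)C1(Cl)Cl | intermediate
5 | 2-chloro-3-(3,4,5-trimethoxybenzyl)cyclobutan-1-one (racemic, both diastereomers) | O=C1CC(Cc2cc(OC)c(OC)c(OC)c2)C1Cl | intermediate
6 | 3-(3,4,5-trimethoxybenzyl)cyclobutan-1-one | O=C1CC(Cc2cc(OC)c(OC)c(OC)c2)C1 | intermediate
7 | 1-hydroperoxy-3-(3,4,5-trimethoxybenzyl)cyclobutan-1-ol (Criegee adduct, cis/trans not defined) | OOC1(O)CC(Cc2cc(OC)c(OC)c(OC)c2)C1 | intermediate
8 | (R)-4-(3,4,5-trimethoxybenzyl)dihydrofuran-2(3H)-one | O=C1OC[C@H](Cc2cc(OC)c(OC)c(OC)c2)C1 | intermediate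
9 | syringaldehyde (4-hydroxy-3,5-dimethoxybenzaldehyde) | O=Cc1cc(OC)c(O)c(OC)c1 | starting material
10 | 4-[(tert-butyldimethylsilyl)oxy]-3,5-dimethoxybenzaldehyde | O=Cc1cc(OC)c(O[Si](C)(C)C(C)(C)C)c(OC)c1 | intermediate
11 | lithium enolate of 8, lithium (R)-4-(3,4,5-trimethoxybenzyl)-4,5-dihydrofuran-2-olate | [Li]OC1=C[C@@H](Cc2cc(OC)c(OC)c(OC)c2)CO1 | intermediate
12 | (3S,4R)-3-{[4-(tert-butyldimethylsilyloxy)-3,5-dimethoxyphenyl](hydroxy)methyl}-4-(3,4,5-trimethoxybenzyl)dihydrofuran-2(3H)-one (both carbinol epimers) | O=C1OC[C@H](Cc2cc(OC)c(OC)c(OC)c2)[C@H]1C(O)c3cc(OC)c(O[Si](C)(C)C(C)(C)C)c(OC)c3 | intermediate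
13 | methanesulfonate of 12 (both carbinol epimers) | O=C1OC[C@H](Cc2cc(OC)c(OC)c(OC)c2)[C@H]1C(OS(C)(=O)=O)c3cc(OC)c(O[Si](C)(C)C(C)(C)C)c(OC)c3 | intermediate
14 | (R,E)-3-{4-[(tert-butyldimethylsilyl)oxy]-3,5-dimethoxybenzylidene}-4-(3,4,5-trimethoxybenzyl)dihydrofuran-2(3H)-one | COc1cc(/C=C2/C(=O)OC[C@@H]2Cc2cc(OC)c(OC)c(OC)c2)cc(OC)c1O[Si](C)(C)C(C)(C)C | intermediate
15 | (R,E)-3-(4-hydroxy-3,5-dimethoxybenzylidene)-4-(3,4,5-trimethoxybenzyl)dihydrofuran-2(3H)-one | COc1cc(/C=C2/C(=O)OC[C@@H]2Cc2cc(OC)c(OC)c(OC)c2)cc(OC)c1O | target

**Count and risks**

Total step count: 7. Longest linear sequence: 6 (steps 1, 2, 3, 5, 6, 7); step 4 is a one-step side branch.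

Steps most likely to fail:

1. Step 3. The catalyst may discriminate poorly between the two enantiotopic methylenes, because the benzyl substituent sits one carbon further from the ring than the aryl groups for which this catalysis works best, and the lactone would then be formed with low enantiomeric purity. Fallback, setting out from 6 and returning at 8: enantioselective deprotonation of 6 with lithium bis(1-phenylethyl)amide (the R,R or S,S antipode chosen to give the R enol ether) in THF at −100 °C with Me3SiCl present as internal quench should give the silyl enol ether (R)-trimethyl{[3-(3,4,5-trimethoxybenzyl)cyclobut-1-en-1-yl]oxy}silane F1. Ozonolysis of the enol ether double bond in CH2Cl2/MeOH at −78 °C with NaBH4 work-up should give (R)-4-hydroxy-3-(3,4,5-trimethoxybenzyl)butanoic acid F2, which closes to 8 on acidification with aqueous HCl. Here the stereocenter is set by a stoichiometric chiral base choosing between enantiotopic α-protons instead of a catalyst choosing between migrating groups.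

2. Step 6. The elimination may give the Z isomer alongside the E isomer, and DBU may remove the C4 proton of the product by vinylogous enolisation, which would erode the configuration at C4 or move the double bond into the ring. Fallback, setting out from 8 and returning at 14 (it replaces steps 5 and 6): treatment of 8 with LiN(i-Pr)2 and diethyl chlorophosphate in THF at −78 °C should give the enol phosphate diethyl (R)-4-(3,4,5-trimethoxybenzyl)-4,5-dihydrofuran-2-yl phosphate F3. With a second equivalent of LiN(i-Pr)2 this should rearrange by 1,3-phosphoryl shift from oxygen to carbon to diethyl [(4S)-2-oxo-4-(3,4,5-trimethoxybenzyl)oxolan-3-yl]phosphonate F4 (C3 epimers; spatial arrangement at C4 as in 8, the descriptor changing only through the priority of phosphorus). Horner–Wadsworth–Emmons olefination of the phosphonate with aldehyde 10 (NaH, THF, 0 °C to rt) should then give 14 directly, with the E selectivity usual for α-phosphono lactones and aromatic aldehydes and without a separate strong-base elimination.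

3. Step 1. Dichloroketene may oligomerise faster than it adds to the unactivated monosubstituted alkene, and zinc halide Lewis acidity may cause acylation of the electron-rich ring, so that conversion to 4 is poor. Fallback, setting out from 1 and returning at 6 (it replaces steps 1 and 2): N,N-dimethylacetamide, Tf2O and 2,4,6-collidine in ClCH2CH2Cl should generate N,N-dimethylketeniminium trifluoromethanesulfonate F5 in the flask. Its [2+2] cycloaddition with the alkene of 1 at reflux should give N,N-dimethyl-3-(3,4,5-trimethoxybenzyl)cyclobutan-1-iminium trifluoromethanesulfonate F6, which is hydrolysed with water to 6 with no dechlorination step.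

**Further compounds**

F1 | step 3 | (R)-trimethyl{[3-(3,4,5-trimethoxybenzyl)cyclobut-1-en-1-yl]oxy}silane | C[Si](C)(C)OC1=C[C@H](Cc2cc(OC)c(OC)c(OC)c2)C1
F2 | step 3 | (R)-4-hydroxy-3-(3,4,5-trimethoxybenzyl)butanoic acid | OC[C@H](Cc1cc(OC)c(OC)c(OC)c1)CC(=O)O
F3 | step 6 | diethyl (R)-4-(3,4,5-trimethoxybenzyl)-4,5-dihydrofuran-2-yl phosphate | CCOP(=O)(OCC)OC1=C[C@@H](Cc2cc(OC)c(OC)c(OC)c2)CO1
F4 | step 6 | diethyl [(4S)-2-oxo-4-(3,4,5-trimethoxybenzyl)oxolan-3-yl]phosphonate (C3 epimers) | CCOP(=O)(OCC)C1C(=O)OC[C@@H]1Cc2cc(OC)c(OC)c(OC)c2
F5 | step 1 | N,N-dimethylketeniminium trifluoromethanesulfonate | C=C=[N+](C)C.[O-]S(=O)(=O)C(F)(F)F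
F6 | step 1 | N,N-dimethyl-3-(3,4,5-trimethoxybenzyl)cyclobutan-1-iminium trifluoromethanesulfonate | C[N+](C)=C1CC(Cc2cc(OC)c(OC)c(OC)c2)C1.[O-]S(=O)(=O)C(F)(F)F
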